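Ring C is disconnected at C4–C4a, C3–O and O1–C2. C4 and C3 lie β and α to a latent C2 aldehyde, and ring A is a resorcinol whose carbon ortho to OH can bond to C4 while that hydroxyl caps C2. In one flask, two amines used in sequence join a ring D enal, a ring A phenol and benzoyl peroxide into the 3,4-trans 2-hydroxy-4-arylchroman-3-yl benzoate, setting C4 and C3. The precursors are an (E)-2-bromo-4,6-bis(pivaloyloxy)cinnamaldehyde and 3-(triisopropylsilyloxy)phenol. The benzoate then steers a C2 arylation to the 2,3-trans flavan; Heck coupling and deprotection finish the synthesis.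

Key step: step 5

Remark on the chemistry: a single amine that covers the same face of the iminium ion and of the enamine would place the benzoate cis to ring D, so the 3,4-trans array is assigned to two amines of opposite facial bias used one after the other; ring D carries pivalates (a less electron-rich, better acceptor enal), ring A a TIPS ether (bulk at the two unwanted ring carbons), and (4-bromophenoxy)(tert-butyl)dimethylsilane is taken as a commercial starting material.

Step 1
Reactants: 1 5-bromoresorcinol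
Product: 2 2-bromo-4,6-dihydroxybenzaldehyde
Conditions: POCl3, DMF, MeCN, 0 °C → rt; then H2O, 50 °C
Reagents that add atoms: N,N-dimethylformamide CN(C)C=O (formyl carbon); water O (formyl oxygen)
Why: Vilsmeier–Haack formylation, in which the chloroiminium ion should attack the ring carbon para to one hydroxyl and ortho to the other (next to bromine), as resorcinol and its 5-substituted congeners do, and hydrolysis of the iminium salt frees the aldehyde.

Step 2
Reactants: 2 2-bromo-4,6-dihydroxybenzaldehyde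
Product: 3 2-bromo-4,6-bis(pivaloyloxy)benzaldehyde
Conditions: PivCl, Et3N, DMAP (cat.), CH2Cl2, 0 °C → rt
Reagents that add atoms: pivaloyl chloride CC(C)(C)C(=O)Cl
Why: DMAP-catalysed esterification of both phenols, giving acyl groups that make ring D electron-poor and that should survive every step up to the reductive ester cleavage.

Step 3
Reactants: 3 2-bromo-4,6-bis(pivaloyloxy)benzaldehyde
Product: 4 (E)-3-[2-bromo-4,6-bis(pivaloyloxy)phenyl]acrylaldehyde
Conditions: Ph3P=CHCHO (1.1 equiv), toluene, 80 °C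
Reagents that add atoms: (triphenylphosphoranylidene)acetaldehyde O=CC=P(c1ccccc1)(c1ccccc1)c1ccccc1
Why: Wittig olefination with the stabilised formyl ylide should give the E-enal, the electron-poor aryl aldehyde reacting faster than the product enal so that double homologation stays minor.

Step 4
Reactants: 5 resorcinol
Product: 6 3-(triisopropylsilyloxy)phenol
Conditions: 5 (3 equiv), TIPSCl (1 equiv), imidazole, DMF, 0 °C → rt
Reagents that add atoms: triisopropylsilyl chloride CC(C)[Si](Cl)(C(C)C)C(C)C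
Why: Silyl ether formation on an excess of the diol should give mainly the monoether, the surplus resorcinol being removed by aqueous washing.

Step 5
Reactants: 4 (E)-3-[2-bromo-4,6-bis(pivaloyloxy)phenyl]acrylaldehyde; 6 3-(triisopropylsilyloxy)phenol; 7 benzoyl peroxide
Product: 9 (3S,4S)-4-[2-bromo-4,6-bis(pivaloyloxy)phenyl]-2-hydroxy-7-(triisopropylsilyloxy)chroman-3-yl benzoate (anomers at C2), via chroman-2-ol 8 (not isolated)
Conditions: (2R,5R)-5-benzyl-2-tert-butyl-3-methylimidazolidin-4-one·TFA (20 mol %), 6 (1.5 equiv), CHCl3, 0 °C → rt; then (S)-2-(triphenylmethyl)pyrrolidine (30 mol %), hydroquinone (10 mol %), 7 (1.3 equiv), THF, 0 °C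
Reagents that add atoms: none
Why: Proposed new method: the imidazolidinone condenses with enal 4 to an E-iminium ion whose β-carbon (the future C4) is attacked by the carbon of phenol 6 that is ortho to OH and para to OSi, hydrolysis and 6-exo-trig addition of the phenol oxygen to the freed aldehyde (O1–C2) give lactol 8, and the open-chain fraction of 8 then forms an enamine with the pyrrolidine that attacks a peroxide oxygen of 7 (C3–O) before the α-benzoyloxy aldehyde recloses in the same 6-exo-trig mode to 9. The closest known reaction types are amine-catalysed Friedel–Crafts alkylation–lactolisation of electron-rich phenols with enals, iminium–enamine cascades that pair a conjugate Friedel–Crafts addition with α-halogenation, cycle-specific cascades in which a second amine of chosen handedness sets the α-centre, and amine-catalysed α-benzoyloxylation of aldehydes with benzoyl peroxide, but their union on a phenol nucleophile with lactol trapping is not known. C4 is set by the (2R,5R)-imidazolidinone, whose benzyl group covers one face of the iminium ion so that ring A adds to the other (4S). C3 is set by the (S)-pyrrolidine, whose trityl group covers the enamine face on which ring A entered, so that the benzoate enters from the opposite face and ends trans to ring D (3S), while the imidazolidinone, a poor enamine former with this β-branched lactol, should not compete. The step needs ortho-to-hydroxyl regiochemistry, secured by the hydrogen bond from the phenol OH to the counter-ion, by the para silyloxy donor and by the bulk of the TIPS group next to the two other ring carbons, and it needs a reactive acceptor, secured by the pivalates on ring D. Reclosure to the lactol should protect the α-benzoyloxy aldehyde from epimerisation and from a second oxidation.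

Step 6
Reactants: 9 (3S,4S)-4-[2-bromo-4,6-bis(pivaloyloxy)phenyl]-2-hydroxy-7-(triisopropylsilyloxy)chroman-3-yl benzoate
Product: 10 (3S,4S)-2-acetoxy-4-[2-bromo-4,6-bis(pivaloyloxy)phenyl]-7-(triisopropylsilyloxy)chroman-3-yl benzoate (anomers at C2)
Conditions: Ac2O, pyridine, DMAP (cat.), CH2Cl2, 0 °C
Reagents that add atoms: acetic anhydride CC(=O)OC(C)=O
Why: Acetylation of the lactol hydroxyl by acyl transfer should give the anomeric acetate without touching C3 or C4, since the closed lactol keeps the α-benzoyloxy aldehyde away from enolisation.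

Step 7
Reactants: 10 (3S,4S)-2-acetoxy-4-[2-bromo-4,6-bis(pivaloyloxy)phenyl]-7-(triisopropylsilyloxy)chroman-3-yl benzoate; 11 (4-bromophenoxy)(tert-butyl)dimethylsilane
Product: 14 (2R,3S,4S)-4-[2-bromo-4,6-bis(pivaloyloxy)phenyl]-2-[4-(tert-butyldimethylsilyloxy)phenyl]-7-(triisopropylsilyloxy)chroman-3-yl benzoate, via anomeric bromide 12 (not isolated), via arylzinc bromide 13 (not isolated)
Conditions: 10, TMSBr, CH2Cl2, 0 °C, then evaporation; 13 (2 equiv) from 11, n-BuLi, toluene/n-Bu2O, −10 °C, then ZnBr2; combined in toluene/n-Bu2O, 0 → 60 °C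
Reagents that add atoms: none
Why: Acetate–bromide exchange at the anomeric carbon followed by substitution with the arylzinc reagent, the reaction type used for C-arylation of 2-O-acyl glycosyl bromides, should proceed through a cis-fused dioxolan-2-ylium ion formed by the 3-benzoate, so that the aryl group enters C2 anti to O3 and the 2,3-trans (2R) flavan results.

Step 8
Reactants: 15 3,4-dihydroxybenzaldehyde
Product: 16 3,4-bis(tert-butyldimethylsilyloxy)benzaldehyde
Conditions: TBSCl, imidazole, DMF, rt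
Reagents that add atoms: tert-butyldimethylsilyl chloride CC(C)(C)[Si](C)(C)Cl
Why: Silyl ether formation on both catechol hydroxyls under standard imidazole catalysis.

Step 9
Reactants: 16 3,4-bis(tert-butyldimethylsilyloxy)benzaldehyde
Product: 17 3,4-bis(tert-butyldimethylsilyloxy)styrene
Conditions: MePPh3Br (1.2 equiv), KOt-Bu (1.1 equiv), THF, 0 °C; then 16, 0 °C → rt
Reagents that add atoms: methyltriphenylphosphonium bromide C[P+](c1ccccc1)(c1ccccc1)c1ccccc1.[Br-]
Why: Wittig methylenation with the preformed non-stabilised ylide, so that no free alkoxide meets the aryl silyl ethers.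

Step 10
Reactants: 14 (2R,3S,4S)-4-[2-bromo-4,6-bis(pivaloyloxy)phenyl]-2-[4-(tert-butyldimethylsilyloxy)phenyl]-7-(triisopropylsilyloxy)chroman-3-yl benzoate; 17 3,4-bis(tert-butyldimethylsilyloxy)styrene
Product: 18 (2R,3S,4S)-4-{2-[(E)-2-(3,4-bis(tert-butyldimethylsilyloxy)phenyl)ethenyl]-4,6-bis(pivaloyloxy)phenyl}-2-[4-(tert-butyldimethylsilyloxy)phenyl]-7-(triisopropylsilyloxy)chroman-3-yl benzoate
Conditions: Pd[P(t-Bu)3]2 (5 mol %), Cy2NMe, 1,4-dioxane, 80 °C
Reagents that add atoms: none
Why: Mizoroki–Heck reaction in which the bulky electron-rich phosphine allows oxidative addition into the hindered aryl bromide, the aryl group adds to the terminal carbon of the styrene and syn β-hydride elimination should give the E-stilbene, with esters and silyl ethers untouched by the amine base.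

Step 11
Reactants: 18 (2R,3S,4S)-4-{2-[(E)-2-(3,4-bis(tert-butyldimethylsilyloxy)phenyl)ethenyl]-4,6-bis(pivaloyloxy)phenyl}-2-[4-(tert-butyldimethylsilyloxy)phenyl]-7-(triisopropylsilyloxy)chroman-3-yl benzoate
Product: 19 (2R,3S,4S)-4-{2-[(E)-2-(3,4-bis(tert-butyldimethylsilyloxy)phenyl)ethenyl]-4,6-dihydroxyphenyl}-2-[4-(tert-butyldimethylsilyloxy)phenyl]-7-(triisopropylsilyloxy)chroman-3-ol
Conditions: i-Bu2AlH (DIBAL-H, excess), CH2Cl2, −78 → 0 °C; aqueous Rochelle salt
Reagents that add atoms: none
Why: Reductive ester cleavage removes the C3 benzoate and both aryl pivalates as benzyl and neopentyl alcohol without base, which should leave the silyl ethers, the stilbene and all three stereocentres untouched.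

Step 12
Reactants: 19 (2R,3S,4S)-4-{2-[(E)-2-(3,4-bis(tert-butyldimethylsilyloxy)phenyl)ethenyl]-4,6-dihydroxyphenyl}-2-[4-(tert-butyldimethylsilyloxy)phenyl]-7-(triisopropylsilyloxy)chroman-3-ol
Product: 20 (2R,3S,4S)-4-{2-[(E)-2-(3,4-dihydroxyphenyl)ethenyl]-4,6-dihydroxyphenyl}-2-(4-hydroxyphenyl)chroman-3,7-diol (CNP0170061.1)
Conditions: HF·pyridine, pyridine, THF, 0 °C → rt, under argon
Reagents that add atoms: none
Why: Fluoride-mediated desilylation of the four aryl silyl ethers under pyridine-buffered conditions should free the phenols while avoiding phenoxide oxidation and acid-promoted ionisation at C2 or C4.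

Compound list
1 | 5-bromoresorcinol (5-bromobenzene-1,3-diol) | Oc1cc(O)cc(Br)c1 | starting material
2 | 2-bromo-4,6-dihydroxybenzaldehyde | O=Cc1c(O)cc(O)cc1Br | intermediate
3 | 2-bromo-4,6-bis(pivaloyloxy)benzaldehyde | O=Cc1c(OC(=O)C(C)(C)C)cc(OC(=O)C(C)(C)C)cc1Br | intermediate
4 | (E)-3-[2-bromo-4,6-bis(pivaloyloxy)phenyl]acrylaldehyde | O=C/C=C/c1c(OC(=O)C(C)(C)C)cc(OC(=O)C(C)(C)C)cc1Br | intermediate
5 | resorcinol | Oc1cccc(O)c1 | starting material
6 | 3-(triisopropylsilyloxy)phenol | Oc1cccc(O[Si](C(C)C)(C(C)C)C(C)C)c1 | intermediate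
7 | benzoyl peroxide | O=C(OOC(=O)c1ccccc1)c1ccccc1 | starting material
8 | (4S)-4-[2-bromo-4,6-bis(pivaloyloxy)phenyl]-7-(triisopropylsilyloxy)chroman-2-ol (anomers at C2) | OC1Oc2cc(O[Si](C(C)C)(C(C)C)C(C)C)ccc2[C@@H](c2c(OC(=O)C(C)(C)C)cc(OC(=O)C(C)(C)C)cc2Br)C1 | intermediate
9 | (3S,4S)-4-[2-bromo-4,6-bis(pivaloyloxy)phenyl]-2-hydroxy-7-(triisopropylsilyloxy)chroman-3-yl benzoate (anomers at C2) | OC1Oc2cc(O[Si](C(C)C)(C(C)C)C(C)C)ccc2[C@@H](c2c(OC(=O)C(C)(C)C)cc(OC(=O)C(C)(C)C)cc2Br)[C@@H]1OC(=O)c1ccccc1 | intermediate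
10 | (3S,4S)-2-acetoxy-4-[2-bromo-4,6-bis(pivaloyloxy)phenyl]-7-(triisopropylsilyloxy)chroman-3-yl benzoate (anomers at C2) | CC(=O)OC1Oc2cc(O[Si](C(C)C)(C(C)C)C(C)C)ccc2[C@@H](c2c(OC(=O)C(C)(C)C)cc(OC(=O)C(C)(C)C)cc2Br)[C@@H]1OC(=O)c1ccccc1 | intermediate
11 | (4-bromophenoxy)(tert-butyl)dimethylsilane | CC(C)(C)[Si](C)(C)Oc1ccc(Br)cc1 | starting material
12 | (3S,4S)-2-bromo-4-[2-bromo-4,6-bis(pivaloyloxy)phenyl]-7-(triisopropylsilyloxy)chroman-3-yl benzoate (anomers at C2) | BrC1Oc2cc(O[Si](C(C)C)(C(C)C)C(C)C)ccc2[C@@H](c2c(OC(=O)C(C)(C)C)cc(OC(=O)C(C)(C)C)cc2Br)[C@@H]1OC(=O)c1ccccc1 | intermediate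
13 | [4-(tert-butyldimethylsilyloxy)phenyl]zinc bromide | CC(C)(C)[Si](C)(C)Oc1ccc([Zn]Br)cc1 | intermediate
14 | (2R,3S,4S)-4-[2-bromo-4,6-bis(pivaloyloxy)phenyl]-2-[4-(tert-butyldimethylsilyloxy)phenyl]-7-(triisopropylsilyloxy)chroman-3-yl benzoate | CC(C)(C)[Si](C)(C)Oc1ccc([C@H]2Oc3cc(O[Si](C(C)C)(C(C)C)C(C)C)ccc3[C@@H](c3c(OC(=O)C(C)(C)C)cc(OC(=O)C(C)(C)C)cc3Br)[C@@H]2OC(=O)c2ccccc2)cc1 | intermediate
15 | 3,4-dihydroxybenzaldehyde | O=Cc1ccc(O)c(O)c1 | starting material
16 | 3,4-bis(tert-butyldimethylsilyloxy)benzaldehyde | O=Cc1ccc(O[Si](C)(C)C(C)(C)C)c(O[Si](C)(C)C(C)(C)C)c1 | intermediate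
17 | 3,4-bis(tert-butyldimethylsilyloxy)styrene | C=Cc1ccc(O[Si](C)(C)C(C)(C)C)c(O[Si](C)(C)C(C)(C)C)c1 | intermediate
18 | (2R,3S,4S)-4-{2-[(E)-2-(3,4-bis(tert-butyldimethylsilyloxy)phenyl)ethenyl]-4,6-bis(pivaloyloxy)phenyl}-2-[4-(tert-butyldimethylsilyloxy)phenyl]-7-(triisopropylsilyloxy)chroman-3-yl benzoate | CC(C)(C)[Si](C)(C)Oc1ccc([C@H]2Oc3cc(O[Si](C(C)C)(C(C)C)C(C)C)ccc3[C@@H](c3c(OC(=O)C(C)(C)C)cc(OC(=O)C(C)(C)C)cc3/C=C/c3ccc(O[Si](C)(C)C(C)(C)C)c(O[Si](C)(C)C(C)(C)C)c3)[C@@H]2OC(=O)c2ccccc2)cc1 | intermediate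
19 | (2R,3S,4S)-4-{2-[(E)-2-(3,4-bis(tert-butyldimethylsilyloxy)phenyl)ethenyl]-4,6-dihydroxyphenyl}-2-[4-(tert-butyldimethylsilyloxy)phenyl]-7-(triisopropylsilyloxy)chroman-3-ol | CC(C)(C)[Si](C)(C)Oc1ccc([C@H]2Oc3cc(O[Si](C(C)C)(C(C)C)C(C)C)ccc3[C@@H](c3c(O)cc(O)cc3/C=C/c3ccc(O[Si](C)(C)C(C)(C)C)c(O[Si](C)(C)C(C)(C)C)c3)[C@@H]2O)cc1 | intermediate
20 | (2R,3S,4S)-4-{2-[(E)-2-(3,4-dihydroxyphenyl)ethenyl]-4,6-dihydroxyphenyl}-2-(4-hydroxyphenyl)chroman-3,7-diol | Oc1ccc([C@H]2Oc3cc(O)ccc3[C@@H](c3c(O)cc(O)cc3/C=C/c3ccc(O)c(O)c3)[C@@H]2O)cc1 | target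

Total step count: 12. Longest linear sequence: 9 steps (steps 1, 2, 3, 5, 6, 7, 10, 11, 12).

Steps most likely to fail

Step 5. The hindered iminium ion may be attacked slowly or at oxygen. In the second stage the imidazolidinone or the C4 centre may override the pyrrolidine, so that facial control at C3 is lost. Oxidation of phenol and amines by the peroxide may also outrun enamine oxygenation. Should only the sense of the pyrrolidine prove wrong, its enantiomer is used. The fallback sets out from 4 and 6 and returns at 12, using known reaction types only. The Friedel–Crafts alkylation–lactolisation is run alone, as is known for electron-rich phenols with enals, and lactol 8 is isolated. Acid-catalysed dehydration (PPTS, toluene, 80 °C, molecular sieves) should give (4S)-4-[2-bromo-4,6-bis(pivaloyloxy)phenyl]-7-(triisopropylsilyloxy)-4H-chromene F1. Dihydroxylation of this enol ether (OsO4 cat., NMO, acetone/H2O) on the face away from ring D should give the 2,3-cis chroman-2,3-diol F2, with O3 trans to ring D. Benzoylation (BzCl, pyridine, DMAP) gives the 2,3-dibenzoate F3, whose anomeric benzoate is exchanged with TMSBr to give 12.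

Step 7. The arylzinc reagent may attack the dioxolan-2-ylium carbon instead of C2, the bromide may lose HBr to a chromene, or facial control at C2 may be incomplete. The fallback sets out from 9 and returns at 14. Lactol 9 is treated at −78 °C in THF with the Grignard reagent made from 11 and Mg (2.2 equiv). The first equivalent opens the lactol as its phenoxide and the second adds to the aldehyde, giving the benzylic carbinol F4 as a mixture at the new centre. Catalytic camphorsulfonic acid in CH2Cl2 at 0 °C then ionises the p-silyloxybenzylic alcohol; the 3-benzoate bridges the cation and the ring A phenol closes O1–C2 anti to it, which should give 14.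

Step 10. Oxidative addition next to the diarylmethine carbon may be slow, leading to protodebromination, or insertion may give the 1,1-diarylethene regioisomer. The fallback sets out from 14 and 17 and returns at 18. Cross-metathesis of 17 with vinylboronic acid pinacol ester (second-generation Grubbs catalyst, CH2Cl2, 40 °C) should give the (E)-styrylboronate F5. Suzuki–Miyaura coupling of F5 with 14 (Pd(OAc)2, SPhos, K3PO4, THF/H2O, 40 °C) then gives 18.

Further compounds
F1 | step 5 | (4S)-4-[2-bromo-4,6-bis(pivaloyloxy)phenyl]-7-(triisopropylsilyloxy)-4H-chromene | C1=C[C@H](c2c(OC(=O)C(C)(C)C)cc(OC(=O)C(C)(C)C)cc2Br)c2ccc(O[Si](C(C)C)(C(C)C)C(C)C)cc2O1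
F2 | step 5 | (3S,4S)-4-[2-bromo-4,6-bis(pivaloyloxy)phenyl]-7-(triisopropylsilyloxy)chroman-2,3-diol (2,3-cis as formed, C2 free to anomerise) | OC1Oc2cc(O[Si](C(C)C)(C(C)C)C(C)C)ccc2[C@@H](c2c(OC(=O)C(C)(C)C)cc(OC(=O)C(C)(C)C)cc2Br)[C@@H]1O
F3 | step 5 | (3S,4S)-4-[2-bromo-4,6-bis(pivaloyloxy)phenyl]-7-(triisopropylsilyloxy)chroman-2,3-diyl dibenzoate | O=C(OC1Oc2cc(O[Si](C(C)C)(C(C)C)C(C)C)ccc2[C@@H](c2c(OC(=O)C(C)(C)C)cc(OC(=O)C(C)(C)C)cc2Br)[C@@H]1OC(=O)c1ccccc1)c1ccccc1
F4 | step 7 | (2S,3S)-3-[2-bromo-4,6-bis(pivaloyloxy)phenyl]-1-[4-(tert-butyldimethylsilyloxy)phenyl]-1-hydroxy-3-[2-hydroxy-4-(triisopropylsilyloxy)phenyl]propan-2-yl benzoate (both C1 epimers) | OC(c1ccc(O[Si](C)(C)C(C)(C)C)cc1)[C@@H](OC(=O)c1ccccc1)[C@H](c1c(OC(=O)C(C)(C)C)cc(OC(=O)C(C)(C)C)cc1Br)c1ccc(O[Si](C(C)C)(C(C)C)C(C)C)cc1O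
F5 | step 10 | (E)-2-[3,4-bis(tert-butyldimethylsilyloxy)styryl]-4,4,5,5-tetramethyl-1,3,2-dioxaborolane | CC1(C)OB(/C=C/c2ccc(O[Si](C)(C)C(C)(C)C)c(O[Si](C)(C)C(C)(C)C)c2)OC1(C)C
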